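**Retrosynthetic overview**
- Feature: in ring A (the benzene ring of the benzofuran) C3a and C4 are neighbours. C3a holds furan carbon C3, C4 holds the side-chain CH2, and C7a–O1 flanks C3a on the other side. Ring A therefore reads as an aryl iodide with iodine at C3a, a blocked ortho position at C7a and a free ortho C4–H, ready for ipso/ortho difunctionalization.
- Moracin Q ⇒ (benzyl ether hydrogenolysis, carbinol oxidation) 4-(2-hydroxy-3-methylbutyl)benzofuran ⇒ (O1–C2, 5-endo-dig) 2-alkynylphenol ⇒ (MOM cleavage) protected alkynyl carbinol.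
- Alkynyl carbinol ⇒ (C4–CH2 and C3a–C3 in one palladium/norbornene operation) iodoarene + 2-isopropyloxirane + 3,5-bis(benzyloxy)phenylacetylene.
- Iodoarene ⇐ O-benzylisovanillin (Baeyer–Villiger/methanolysis, iodination, MOM ether). Alkyne ⇐ 3,5-bis(benzyloxy)benzaldehyde (Ohira–Bestmann).
- Ring order: ring A and ring C (the resorcinol ring) are bought. Furan ring B is the only ring made, and it is closed after the key step.

Key step: step 5

Assumption: the target has no stereocentre, and the carbinol carbon brought in by the epoxide is later oxidized to the ketone. The racemic epoxide is therefore used, and the carbinol intermediates are racemates drawn without stereo descriptors.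

Step 1
Reactants: 1 3-(benzyloxy)-4-methoxybenzaldehyde
Product: 3 3-(benzyloxy)-4-methoxyphenol, via aryl formate 2 (not isolated)
Conditions: mCPBA, CH2Cl2, 0 °C to rt; aq NaHCO3 wash; then K2CO3 (cat.), MeOH, rt
Reagents that add atoms: 3-chloroperoxybenzoic acid (mCPBA), O=C(OO)c1cccc(Cl)c1
Why: Baeyer–Villiger oxidation (the peracid form of the Dakin reaction), in which the aryl group activated by its para methoxy group migrates to oxygen, followed by base-catalysed methanolysis of the labile aryl formate.

Step 2
Reactants: 3 3-(benzyloxy)-4-methoxyphenol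
Product: 4 5-(benzyloxy)-2-iodo-4-methoxyphenol
Conditions: NIS (1.0 equiv), MeCN, 0 °C, dark
Reagents that add atoms: N-iodosuccinimide, O=C1CCC(=O)N1I
Why: Electrophilic aromatic iodination goes to the position ortho to the hydroxyl that is also para to the benzyloxy group, because the other ortho site is squeezed between two oxygen substituents.

Step 3
Reactants: 4 5-(benzyloxy)-2-iodo-4-methoxyphenol
Product: 5 1-(benzyloxy)-4-iodo-2-methoxy-5-(methoxymethoxy)benzene
Conditions: NaH, MOMCl, THF, 0 °C to rt
Reagents that add atoms: chloromethyl methyl ether (MOMCl), COCCl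
Why: Williamson-type O-alkylation of the sodium phenoxide with the reactive chloromethyl ether gives an acetal that tolerates carbonate bases and palladium catalysis at elevated temperature.

Step 4
Reactants: 6 3,5-bis(benzyloxy)benzaldehyde
Product: 7 1,3-bis(benzyloxy)-5-ethynylbenzene
Conditions: dimethyl (1-diazo-2-oxopropyl)phosphonate, K2CO3, MeOH, rt
Reagents that add atoms: dimethyl (1-diazo-2-oxopropyl)phosphonate (Ohira–Bestmann reagent), COP(=O)(OC)C(=[N+]=[N-])C(C)=O
Why: In the Ohira–Bestmann variant of the Seyferth–Gilbert homologation, deacylation liberates dimethyl (diazomethyl)phosphonate, its anion olefinates the aldehyde, and loss of nitrogen with a 1,2-hydrogen shift gives the terminal alkyne without harm to the benzyl ethers.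

Step 5
Reactants: 5 1-(benzyloxy)-4-iodo-2-methoxy-5-(methoxymethoxy)benzene; 7 1,3-bis(benzyloxy)-5-ethynylbenzene; 8 rac-2-isopropyloxirane
Product: 9 rac-1-[3-(benzyloxy)-6-{[3,5-bis(benzyloxy)phenyl]ethynyl}-2-methoxy-5-(methoxymethoxy)phenyl]-3-methylbutan-2-ol
Conditions: Pd(OAc)2 (10 mol %), XPhos (20 mol %), potassium 5-norbornene-2-carboxylate (1 equiv), Cs2CO3 (2 equiv), 8 (4 equiv), NMP, 70 °C, Ar; 7 (1.5 equiv) by syringe pump over 10 h
Reagents that add atoms: none
Why: Proposed new method: zerovalent palladium inserts into the carbon–iodine bond at C3a of 5, the strained alkene of the norbornene mediator inserts into the aryl–palladium bond, and carbonate-assisted palladation of C4–H closes the aryl-norbornyl palladacycle of divalent palladium. This electron-rich palladacycle opens 8 by SN2 attack at the unsubstituted CH2 to reach tetravalent palladium, reductive elimination forms C4–CH2, and because both ortho positions are now filled the norbornene is expelled by β-carbon elimination. The arylpalladium species of divalent palladium left at C3a binds 7, base turns it into the alkynyl complex, and reductive elimination forms C3a–C3 and gives back zerovalent palladium. The closest known reaction types are the Catellani ortho-alkylation with epoxides that ends in a Heck coupling and the Catellani ortho-alkylation with alkyl halides that ends in coupling with a terminal alkyne, and XPhos with Cs2CO3 is chosen because it serves both the epoxide alkylation and copper-free alkynylation. No ring is closed and no stereocentre is controlled, since the carbinol carbon is carried over untouched from racemic 8. Site selectivity rests on C4–H being the only hydrogen ortho to iodine (C7a is blocked by OMOM) and on the steric bias of 8 for its CH2, while the order of events rests on a high mediator-to-alkyne ratio (slow addition of 7) and on C–C(sp) reductive elimination being faster than ipso C–O closure by the pendant alkoxide.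

Step 6
Reactants: 9 rac-1-[3-(benzyloxy)-6-{[3,5-bis(benzyloxy)phenyl]ethynyl}-2-methoxy-5-(methoxymethoxy)phenyl]-3-methylbutan-2-ol
Product: 10 rac-5-(benzyloxy)-2-{[3,5-bis(benzyloxy)phenyl]ethynyl}-3-(2-hydroxy-3-methylbutyl)-4-methoxyphenol
Conditions: conc. HCl (cat.), MeOH/THF, 40 °C
Reagents that add atoms: none
Why: Acid-catalysed transacetalization of the phenolic MOM ether to methanol is far faster than protonation of the diarylalkyne and leaves the benzyl ethers, the methyl ether and the secondary alcohol untouched.

Step 7
Reactants: 10 rac-5-(benzyloxy)-2-{[3,5-bis(benzyloxy)phenyl]ethynyl}-3-(2-hydroxy-3-methylbutyl)-4-methoxyphenol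
Product: 11 rac-1-{6-(benzyloxy)-2-[3,5-bis(benzyloxy)phenyl]-5-methoxy-1-benzofuran-4-yl}-3-methylbutan-2-ol
Conditions: Cs2CO3 (20 mol %), DMF, 60 °C, Ar
Reagents that add atoms: none
Why: In this base-catalysed 5-endo-dig hydroalkoxylation of a 2-alkynylphenol, carbonate deprotonates only the phenol, the phenoxide adds to the alkyne carbon bearing ring C (O1–C2), and the C3 anion is protonated while the much less acidic side-chain alcohol stays neutral.

Step 8
Reactants: 11 rac-1-{6-(benzyloxy)-2-[3,5-bis(benzyloxy)phenyl]-5-methoxy-1-benzofuran-4-yl}-3-methylbutan-2-ol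
Product: 12 1-{6-(benzyloxy)-2-[3,5-bis(benzyloxy)phenyl]-5-methoxy-1-benzofuran-4-yl}-3-methylbutan-2-one
Conditions: Dess–Martin periodinane, CH2Cl2, 0 °C to rt
Reagents that add atoms: none
Why: Dess–Martin oxidation of the secondary alcohol under nearly neutral conditions, at a stage where no free phenol is present and the benzofuran and benzyl ethers are inert, removes the only stereocentre.

Step 9
Reactants: 12 1-{6-(benzyloxy)-2-[3,5-bis(benzyloxy)phenyl]-5-methoxy-1-benzofuran-4-yl}-3-methylbutan-2-one
Product: 13 moracin Q, 1-[2-(3,5-dihydroxyphenyl)-6-hydroxy-5-methoxy-1-benzofuran-4-yl]-3-methylbutan-2-one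
Conditions: H2 (1 atm), 10% Pd/C, EtOAc/MeOH, rt
Reagents that add atoms: none
Why: Catalytic hydrogenolysis cleaves the three benzylic C–O bonds at atmospheric pressure, under which the aromatic 2-arylbenzofuran, the aryl methyl ether and the non-benzylic ketone are expected to persist.

**Compound list**
1 | 3-(benzyloxy)-4-methoxybenzaldehyde | COc1ccc(C=O)cc1OCc1ccccc1 | starting material
2 | 3-(benzyloxy)-4-methoxyphenyl formate | COc1ccc(OC=O)cc1OCc1ccccc1 | intermediate (not isolated)
3 | 3-(benzyloxy)-4-methoxyphenol | COc1ccc(O)cc1OCc1ccccc1 | intermediate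
4 | 5-(benzyloxy)-2-iodo-4-methoxyphenol | COc1cc(I)c(O)cc1OCc1ccccc1 | intermediate
5 | 1-(benzyloxy)-4-iodo-2-methoxy-5-(methoxymethoxy)benzene | COCOc1cc(OCc2ccccc2)c(OC)cc1I | intermediate
6 | 3,5-bis(benzyloxy)benzaldehyde | O=Cc1cc(OCc2ccccc2)cc(OCc2ccccc2)c1 | starting material
7 | 1,3-bis(benzyloxy)-5-ethynylbenzene | C#Cc1cc(OCc2ccccc2)cc(OCc2ccccc2)c1 | intermediate
8 | rac-2-isopropyloxirane (1,2-epoxy-3-methylbutane) | CC(C)C1CO1 | starting material
9 | rac-1-[3-(benzyloxy)-6-{[3,5-bis(benzyloxy)phenyl]ethynyl}-2-methoxy-5-(methoxymethoxy)phenyl]-3-methylbutan-2-ol | COCOc1cc(OCc2ccccc2)c(OC)c(CC(O)C(C)C)c1C#Cc1cc(OCc2ccccc2)cc(OCc2ccccc2)c1 | intermediate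
10 | rac-5-(benzyloxy)-2-{[3,5-bis(benzyloxy)phenyl]ethynyl}-3-(2-hydroxy-3-methylbutyl)-4-methoxyphenol | Oc1cc(OCc2ccccc2)c(OC)c(CC(O)C(C)C)c1C#Cc1cc(OCc2ccccc2)cc(OCc2ccccc2)c1 | intermediate
11 | rac-1-{6-(benzyloxy)-2-[3,5-bis(benzyloxy)phenyl]-5-methoxy-1-benzofuran-4-yl}-3-methylbutan-2-ol | COc1c(OCc2ccccc2)cc2oc(-c3cc(OCc4ccccc4)cc(OCc4ccccc4)c3)cc2c1CC(O)C(C)C | intermediate
12 | 1-{6-(benzyloxy)-2-[3,5-bis(benzyloxy)phenyl]-5-methoxy-1-benzofuran-4-yl}-3-methylbutan-2-one | COc1c(OCc2ccccc2)cc2oc(-c3cc(OCc4ccccc4)cc(OCc4ccccc4)c3)cc2c1CC(=O)C(C)C | intermediate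
13 | moracin Q | COc1c(O)cc2oc(-c3cc(O)cc(O)c3)cc2c1CC(=O)C(C)C | target

Total step count: 9. Longest linear sequence: 8 steps (1 → 3 → 4 → 5 → 9 → 10 → 11 → 12 → 13). Step 4 is the side branch.

**Steps most likely to fail**

Step 5 (proposed new method).
- The terminal alkyne may capture the first arylpalladium species before the norbornene unit inserts, which amounts to premature ipso alkynylation.
- The alkyne may also protonate the palladacycle while the sluggish epoxide has not yet reacted.
- Palladation of the C4–H bond next to the methoxy group may be slow.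
- The pendant alkoxide may close onto C3a or add 6-exo-dig to the new alkyne.

The fallback uses known chemistry. It sets out from 8, uses 5 and 7, and comes back at 9. The epoxide is replaced by a primary alkyl iodide, the electrophile class for which the alkyne-terminated Catellani alkylation is established, and the oxygen is masked so that no alkoxide is ever present. Epoxide 8 is opened at its CH2 with LiI and AcOH in THF to rac-1-iodo-3-methylbutan-2-ol F1. Silylation with TBSOTf and 2,6-lutidine in CH2Cl2 at 0 °C gives rac-tert-butyl[(1-iodo-3-methylbutan-2-yl)oxy]dimethylsilane F2. Compounds 5, F2 and 7 are joined under Pd(OAc)2, tri(2-furyl)phosphine, norbornene and Cs2CO3 in MeCN at 80 °C, with slow addition of 7. This should give rac-tert-butyl({1-[3-(benzyloxy)-6-{[3,5-bis(benzyloxy)phenyl]ethynyl}-2-methoxy-5-(methoxymethoxy)phenyl]-3-methylbutan-2-yl}oxy)dimethylsilane F3. TBAF in THF at rt then returns 9.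

Step 7.
- The side-chain hydroxyl may compete with the phenoxide for the alkyne (6-exo-dig against 5-endo-dig closure).
- Anionic addition to an alkyne attached to the very electron-rich ring A may be sluggish.

The fallback sets out from 9 and comes back at 12. It removes the hydroxyl before ring closure and switches from anionic to carbophilic activation. Dess–Martin oxidation of 9 gives 1-[3-(benzyloxy)-6-{[3,5-bis(benzyloxy)phenyl]ethynyl}-2-methoxy-5-(methoxymethoxy)phenyl]-3-methylbutan-2-one F4. Catalytic HCl in MeOH/THF then frees 1-[3-(benzyloxy)-6-{[3,5-bis(benzyloxy)phenyl]ethynyl}-5-hydroxy-2-methoxyphenyl]-3-methylbutan-2-one F5. AuCl3 (5 mol %) in MeCN at rt activates the alkyne for 5-endo-dig attack by the phenol, now the only protic nucleophile, and delivers 12 directly.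

Step 9.
- The furan C2=C3 bond may be over-reduced on prolonged exposure.
- Cleavage of the hindered C6 benzyl ether may be incomplete.

The fallback sets out from 12 and comes back at 13. The reductive cleavage is replaced by Lewis-acid debenzylation with a cation scavenger: BCl3 and pentamethylbenzene in CH2Cl2 at −78 °C, followed by a methanol quench. These conditions leave the furan double bond alone and should spare the methyl ether at low temperature. This fallback makes no new compound (F0).

**Further compounds**
F1 | step 5 | rac-1-iodo-3-methylbutan-2-ol | CC(C)C(O)CI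
F2 | step 5 | rac-tert-butyl[(1-iodo-3-methylbutan-2-yl)oxy]dimethylsilane | CC(C)C(CI)O[Si](C)(C)C(C)(C)C
F3 | step 5 | rac-tert-butyl({1-[3-(benzyloxy)-6-{[3,5-bis(benzyloxy)phenyl]ethynyl}-2-methoxy-5-(methoxymethoxy)phenyl]-3-methylbutan-2-yl}oxy)dimethylsilane | COCOc1cc(OCc2ccccc2)c(OC)c(CC(O[Si](C)(C)C(C)(C)C)C(C)C)c1C#Cc1cc(OCc2ccccc2)cc(OCc2ccccc2)c1
F4 | step 7 | 1-[3-(benzyloxy)-6-{[3,5-bis(benzyloxy)phenyl]ethynyl}-2-methoxy-5-(methoxymethoxy)phenyl]-3-methylbutan-2-one | COCOc1cc(OCc2ccccc2)c(OC)c(CC(=O)C(C)C)c1C#Cc1cc(OCc2ccccc2)cc(OCc2ccccc2)c1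
F5 | step 7 | 1-[3-(benzyloxy)-6-{[3,5-bis(benzyloxy)phenyl]ethynyl}-5-hydroxy-2-methoxyphenyl]-3-methylbutan-2-one | Oc1cc(OCc2ccccc2)c(OC)c(CC(=O)C(C)C)c1C#Cc1cc(OCc2ccccc2)cc(OCc2ccccc2)c1
F0 | step 9 | none | none
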